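## The problem

The target 27 is a 3-hydroxy-3,4-dihydroisocoumarin. Ring A (C4a, C5 methyl, C6 methoxy, C7 H, C8 hydroxyl, C8a) is fused to a six-membered lactone–lactol (C1 carbonyl, O2, hemiketal C3, C4 bearing a methyl), and C3 carries a CH2–O ester to ring B, a 2',4'-dihydroxy-5',6'-dimethylbenzoate. The lactol is the ring tautomer of a δ-keto acid, so the hetero ring forms by itself once a free C8a carboxyl faces a C3 ketone; what has to be built is the pentasubstituted ring A, whose side chain at C4a lies between the carboxyl and the C5 methyl, and the ester link to ring B. Of the two stereocentres only C4 (S) needs a stereoselective reaction: C3 (R) is a hemiketal that equilibrates through the open form, and C4 is expected to steer it to the anomer with the 3-OH trans to the 4-methyl (OH axial, methyl turned away from the peri C5 methyl). C4 is benzylic and α to the latent ketone, so base, strong acid or long heating of an open-chain keto form can epimerise it, and acid can dehydrate the lactol to the flat isocoumarin and erase both centres. The α-acyloxy ketone and the ester links are base-labile, and the resorcinol of ring B is sensitive to oxidants and electrophiles. The ring B carboxyl is flanked by the C2' hydroxyl and the C6' methyl, so an esterification that activates this acid would need phenol protection and forcing conditions. The feature that opens another way is that the C1'–C6' edge, with the ester carbonyl on C1' and the methyl on C6', is a but-2-ynoate in disguise, while C2'–C5' with their two oxygens and the C5' methyl are the four diene carbons of the bis-silyl dienol ether of a 3-oxopentanoate: ring B can be grown on an ester that is already in place.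

## Retrosynthesis

**27 ⇒ 26 ⇒ 25.** The O2–C3 hemiketal bond is opened to the keto acid 26, and the C8 hydroxyl and C1 carboxyl are then capped as benzyl ether and benzyl ester (25). Closing the lactone by acylation at O2 instead would require a free tertiary hemiketal as nucleophile; opening the hemiketal costs nothing and removes one ring and the C3 stereocentre. The forward step must cleave two benzyl groups without touching the α-acyloxy ketone or the ring B ester, under conditions too mild to dehydrate the lactol; hydrogenolysis over Pd/C fits, and the closure is spontaneous and thermodynamic.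

**25 ⇒ 18 + 22.** The C1'–C2' and C5'–C6' bonds of ring B are cut, giving the but-2-ynoate 18 and the diene 22. The neighbouring cut at the acyl C–O bond leads to a doubly ortho-substituted resorcylic acid that would have to be protected and activated; the cut at the O–CH2 bond (carboxylate alkylation) is sound but needs ring B made separately, and is kept as the reserve. The chosen cut removes the whole of ring B and both phenols at once, leaving an unhindered four-carbon ester. The forward reaction must be regioselective (methyl next to methyl), must prefer the ynoate to the ketone, and must leave C4 alone.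

**18 ⇒ 16 + 17, 16 ⇒ 14.** The CH2–O bond is cut (O–H insertion of the diazoketone 16 into but-2-ynoic acid 17), then the C3–CH2 bond (acylation of a diazoalkane by the acid chloride 15 of acid 14). Building the ketone by enolate or organometallic chemistry would expose C4 to base; the diazoketone route is neutral throughout and delivers the α-acyloxy ketone in the correct oxidation state. The precursor 14 is a 2-arylpropanoic acid, a well-understood class. The forward steps must avoid the ketene pathway at the acid chloride stage and must make O–H insertion faster than any other carbenoid reaction.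

**14 ⇒ 13.** The two C–H bonds at C4 and its methyl are removed, giving the 2-arylacrylic acid 13. Against auxiliary-controlled methylation of an arylacetic acid (an enolate next to an ortho ester) and against setting C4 early (more steps carrying a labile centre), asymmetric hydrogenation creates C4 late, in one step, and nothing before 14 is chiral. The forward reaction must discriminate the faces of a 1,1-disubstituted alkene whose aryl group carries two ortho substituents, and must spare the benzyl groups.

**13 ⇒ 12 ⇒ 11 ⇒ 10 ⇒ 9 ⇒ 7.** Functional groups are adjusted (ethyl ester, benzyl ester and ether, carboxyl from formyl, phenol from methyl ether), then the C8a–C1 bond is cut (formylation of 7). The alternative order, carboxyl first and side chain afterwards, would require a cross-coupling at a bromide flanked by two substituents; introducing the side chain first keeps every C–C bond formation on an uncrowded ring, and that alternative order is held in reserve. The forward sequence needs formylation ortho to the side chain and not between the methoxy groups, cleavage of only the methoxy group next to the formyl group, and hydrolysis of the ethyl ester without loss of the hindered benzyl ester.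

**7 ⇒ 6 ⇒ 4.** The C=CH2 bond (Wittig methylenation of the α-keto ester 6) and the C4a–C4 bond (addition of the aryllithium 5 to an oxalic ester) are cut. This pair of textbook steps replaces a coupling with an α-metallated acrylate. The forward reaction must stop at mono-addition to the oxalate.

**4 ⇒ 3 ⇒ 1.** The C5 methyl is traced to a formyl group (3) and the formyl group to a C–H bond of 1-bromo-3,5-dimethoxybenzene 1. The bromine marks the one ring position, meta to both oxygens, that electrophilic substitution cannot reach; the two oxygen-activated positions beside it then take the methyl and, later, the carboxyl.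

**22 ⇒ 20 ⇒ 19.** Two O–Si bonds are cut: the diene comes from methyl 3-oxopentanoate 19 by stepwise silylation through the enol ether 20 and the dienolate 21.

## Roads not taken

**Alternative 1:** The cut is the C4a–C8a bond of ring A, which unravels the arene into an open-chain polyketide masked as the diketo-dioxinone A2. On heating with benzyl alcohol the dioxinone ring would lose acetone, the acyl ketene would be trapped as a benzyl ester, and aldol addition of the C8a methylene to the C4a ketone followed by dehydration would give the resorcylate A1.
- Merits: ring A with its carboxyl, both oxygens, the C5 methyl and the branched side chain arises from an acyclic precursor, with no substitution on a crowded arene, and C4 comes from a chiral building block. In this respect the road is better than the chosen plan, which needs two formylations, an organolithium addition and a hydrogenation beside two ortho substituents.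
- Weak points: in A2 and in the chain derived from it, C4 is α to a ketone of a 1,3-diketone and enolises easily, so the centre is at risk in the key step itself. The C5 methyl sits between two ketones and must be placed regioselectively on a polycarbonyl chain. After A1 the C6 phenol must be methylated selectively, the acetonide removed, the primary alcohol acylated with the hindered ring B carboxyl (phenols protected, acid activated) and the secondary alcohol oxidised.
- Against the more direct ring A construction, the chosen plan sets a C4 that is created late and never lies next to a 1,3-dicarbonyl, and an ester link made without activating the hindered acid.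

**Alternative 2:** The cut removes O2 from the lactol ring and leaves the α-hydroxy indanone A4, whose carbonyl is the future C1 and whose quaternary carbinol carbon is the future C3. A peracid would insert oxygen between these carbons (Baeyer–Villiger reaction with migration of the oxygen-bearing carbon), or periodic acid would cleave the ketol so that the keto acid recloses; either way the tri-O-benzyl lactol A3 results.
- Merits: in A4 the future C4 is β to the carbonyl and next to a quaternary carbon, so it cannot epimerise before the last stage. That is better than the chosen plan, which carries C4 α to a ketone through four steps. The five-membered ring can be closed by intramolecular acylation, which also fixes the position of the ring A carboxyl.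
- Weak points: the aryl group on the carbonyl is an ortho,para-dialkoxyphenyl group, an excellent migrating group, so insertion on the wrong side and oxidation of the electron-rich rings compete with the wanted insertion. A4 needs a quaternary carbon carrying both OH and an acyloxymethyl group, and its ester must be made by acylating a neopentyl-type alcohol with the hindered, protected ring B carboxyl. Three benzyl ethers have to be removed at the end.
- Against the better-protected C4, the chosen plan sets neutral, non-oxidative conditions from the moment the ketone exists, and an ester link that needs no acylation by the hindered acid.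

**Alternative 3:** The cut runs through ring A at C4a–C5 and C8–C8a and gives the ynoate A6, which carries C4 at its propargylic carbon, the C3 carbinol as a triethylsilyl ether and the finished, benzyl-protected ring B ester, together with the diene A7. The forward step is the same type of cycloaddition and aromatisation as in the chosen plan; loss of methanol would give the salicylate A5 with the C6 methoxy group and the free C8 hydroxyl already differentiated.
- Merits: the crowded C4a–C4 junction and the pentasubstituted ring A form in one step without organometallic chemistry or hydrogenation of a hindered acrylate, and the O-methylation pattern needs no selective step. During the heating C4 is propargylic, not α to a ketone. On both counts this road is better than the chosen plan.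
- Weak points: the alkyne carbon that must bond to the methyl-bearing diene terminus carries a branched, oxygenated secondary alkyl group and not a methyl, so the congested C4a–C5 bond should form more slowly than the C5'–C6' bond of the chosen plan. A6 needs two adjacent stereocentres, one of which is later destroyed by oxidation. Ring B must be made and attached beforehand through the hindered acid with protected phenols. Desilylation, oxidation to the ketone and debenzylation still follow the cycloaddition.
- The chosen plan has to set against it a less hindered dienophile, no redox adjustment after ring formation, fewer protecting groups and an ester link made from but-2-ynoic acid.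

Key step: step 15

Assumption: the hemiketal carbon C3 equilibrates through the open keto acid 26, and the (3R) configuration of the target (3-OH trans to the C4 methyl) is taken to be the thermodynamically preferred anomer, so the route sets only C4.

## Steps

Step 1
Reactants: 1 1-bromo-3,5-dimethoxybenzene
Product: 3 2-bromo-4,6-dimethoxybenzaldehyde, via iminium chloride 2 (not isolated)
Conditions: POCl3, DMF, 0 → 90 °C; then H2O
Reagents that add atoms: N,N-dimethylformamide CN(C)C=O; water O
Why: Vilsmeier–Haack formylation; the carbon flanked by Br and OMe is para to the second methoxy group and should be attacked in preference to the more crowded carbon between the two methoxy groups, and the iminium salt 2 is hydrolysed on work-up.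

Step 2
Reactants: 3 2-bromo-4,6-dimethoxybenzaldehyde
Product: 4 1-bromo-3,5-dimethoxy-2-methylbenzene
Conditions: Et3SiH (excess), CF3CO2H, CH2Cl2, 0 °C → rt
Reagents that add atoms: none
Why: Ionic hydrogenation of an electron-rich benzaldehyde to the methylarene; the ortho and para methoxy groups stabilise the benzylic cation that takes hydride from the silane, and the aryl bromide, which catalytic hydrogenolysis would remove, is untouched. Excess silane should suppress diarylmethane formation.

Step 3
Reactants: 4 1-bromo-3,5-dimethoxy-2-methylbenzene
Product: 6 ethyl 2-(3,5-dimethoxy-2-methylphenyl)-2-oxoacetate, via aryllithium 5 (not isolated)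
Conditions: n-BuLi, THF, −78 °C; then cannulated into diethyl oxalate (3 equiv), THF, −78 °C; aq. NH4Cl
Reagents that add atoms: diethyl oxalate CCOC(=O)C(=O)OCC
Why: Bromine–lithium exchange is faster at −78 °C than deprotonation between the methoxy groups; inverse addition of 5 to excess oxalate should stop at the α-keto ester because the tetrahedral adduct persists until the quench.

Step 4
Reactants: 6 ethyl 2-(3,5-dimethoxy-2-methylphenyl)-2-oxoacetate
Product: 7 ethyl 2-(3,5-dimethoxy-2-methylphenyl)prop-2-enoate
Conditions: Ph3PCH3Br, KOt-Bu, THF, 0 °C → rt
Reagents that add atoms: methyltriphenylphosphonium bromide C[P+](c1ccccc1)(c1ccccc1)c1ccccc1.[Br-]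
Why: Wittig methylenation of the highly electrophilic keto carbonyl of an aryl glyoxylate, a standard entry to 2-arylacrylates; the ester carbonyl does not compete with the ketone for the ylide.

Step 5
Reactants: 7 ethyl 2-(3,5-dimethoxy-2-methylphenyl)prop-2-enoate
Product: 9 ethyl 2-(2-formyl-3,5-dimethoxy-6-methylphenyl)prop-2-enoate, via iminium chloride 8 (not isolated)
Conditions: POCl3, DMF, 0 → 70 °C; then H2O
Reagents that add atoms: N,N-dimethylformamide CN(C)C=O; water O
Why: Vilsmeier–Haack formylation; the carbon ortho to the side chain is para to one methoxy group, whereas the only other free carbon lies between two methoxy groups, one of them pressed toward it by the neighbouring ring methyl, so attack is expected at the wanted site as in step 1. The electron-poor acrylate does not react with the chloroiminium ion.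

Step 6
Reactants: 9 ethyl 2-(2-formyl-3,5-dimethoxy-6-methylphenyl)prop-2-enoate
Product: 10 ethyl 2-(2-formyl-3-hydroxy-5-methoxy-6-methylphenyl)prop-2-enoate
Conditions: BCl3, CH2Cl2, −78 → 0 °C
Reagents that add atoms: none
Why: Chelation-controlled ether cleavage: BCl3 bridges the formyl oxygen and the adjacent methoxy oxygen in a six-membered chelate and chloride removes only that methyl group; the methoxy group para to the aldehyde and the ethyl ester should survive at low temperature.

Step 7
Reactants: 10 ethyl 2-(2-formyl-3-hydroxy-5-methoxy-6-methylphenyl)prop-2-enoate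
Product: 11 2-(3-ethoxy-3-oxoprop-1-en-2-yl)-6-hydroxy-4-methoxy-3-methylbenzoic acid
Conditions: NaClO2, NaH2PO4, 2-methyl-2-butene (large excess), t-BuOH/H2O, rt
Reagents that add atoms: sodium chlorite [Na+].[O-]Cl=O
Why: Pinnick oxidation, a chlorite method that tolerates phenolic aldehydes; the alkene scavenger traps HOCl before it can chlorinate the activated ring, and the buffered medium leaves the acrylate intact.

Step 8
Reactants: 11 2-(3-ethoxy-3-oxoprop-1-en-2-yl)-6-hydroxy-4-methoxy-3-methylbenzoic acid
Product: 12 benzyl 6-(benzyloxy)-2-(3-ethoxy-3-oxoprop-1-en-2-yl)-4-methoxy-3-methylbenzoate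
Conditions: BnBr (2.5 equiv), K2CO3, DMF, rt → 40 °C
Reagents that add atoms: benzyl bromide BrCc1ccccc1
Why: Williamson-type O-alkylation of the carboxylate and of the hydrogen-bonded phenoxide, which DMF and carbonate make possible; any conjugate addition of the carboxylate to the acrylate is reversible and is drained by the irreversible alkylation.

Step 9
Reactants: 12 benzyl 6-(benzyloxy)-2-(3-ethoxy-3-oxoprop-1-en-2-yl)-4-methoxy-3-methylbenzoate
Product: 13 2-{3-(benzyloxy)-2-[(benzyloxy)carbonyl]-5-methoxy-6-methylphenyl}prop-2-enoic acid
Conditions: LiOH, THF/H2O, rt; then 1 M HCl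
Reagents that add atoms: lithium hydroxide [Li+].[OH-]
Why: Saponification; hydroxide attacks the ethyl ester, while the benzyl benzoate flanked by two ortho substituents resists acyl attack, as 2,6-disubstituted benzoates do. No stereocentre exists yet, so base is harmless here.

Step 10
Reactants: 13 2-{3-(benzyloxy)-2-[(benzyloxy)carbonyl]-5-methoxy-6-methylphenyl}prop-2-enoic acid
Product: 14 (2S)-2-{3-(benzyloxy)-2-[(benzyloxy)carbonyl]-5-methoxy-6-methylphenyl}propanoic acid
Conditions: Ru(OAc)2[(S)-BINAP] (2 mol %), H2 (100 atm), MeOH, 30 °C
Reagents that add atoms: none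
Why: Noyori asymmetric hydrogenation of a 2-arylacrylic acid: the carboxylate binds ruthenium, the unhindered CH2 terminus bonds to the metal and hydrogen is delivered to the α-carbon on the face chosen by the (S)-BINAP ligand, which by analogy with other 2-arylpropanoic acids should give the (S)-acid and so set C4. The sense has to be confirmed on this substrate and the (R)-ligand is available; the homogeneous catalyst leaves the benzyl groups alone.

Step 11
Reactants: 14 (2S)-2-{3-(benzyloxy)-2-[(benzyloxy)carbonyl]-5-methoxy-6-methylphenyl}propanoic acid
Product: 16 benzyl 6-(benzyloxy)-2-[(2S)-4-diazo-3-oxobutan-2-yl]-4-methoxy-3-methylbenzoate, via acid chloride 15 (not isolated)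
Conditions: (COCl)2, cat. DMF, CH2Cl2, 0 °C; evaporate; then CH2N2 (excess), Et2O, 0 °C
Reagents that add atoms: diazomethane C=[N+]=[N-]
Why: Acylation of diazomethane by an acid chloride, the first stage of the Arndt–Eistert sequence; no amine base is present, so the ketene pathway that racemises 2-arylpropanoyl chlorides is avoided, and the second equivalent of diazomethane removes HCl.

Step 12
Reactants: 16 benzyl 6-(benzyloxy)-2-[(2S)-4-diazo-3-oxobutan-2-yl]-4-methoxy-3-methylbenzoate; 17 but-2-ynoic acid
Product: 18 benzyl 6-(benzyloxy)-2-[(2S)-4-(but-2-ynoyloxy)-3-oxobutan-2-yl]-4-methoxy-3-methylbenzoate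
Conditions: Rh2(OAc)4 (1 mol %), 17 (3 equiv), CH2Cl2, rt, slow addition of 16
Reagents that add atoms: none
Why: Rh2(OAc)4-catalysed O–H insertion of an α-diazoketone into a carboxylic acid, giving the α-acyloxy ketone; the fairly acidic but-2-ynoic acid in excess should trap the carbenoid faster than it can add to the alkyne or to the ortho-blocked arene, and the neutral medium does not touch C4.

Step 13
Reactants: 19 methyl 3-oxopentanoate
Product: 20 methyl 3-[(trimethylsilyl)oxy]pent-2-enoate
Conditions: Me3SiCl, Et3N, hexane, rt
Reagents that add atoms: chlorotrimethylsilane C[Si](C)(C)Cl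
Why: O-silylation of the enol of a β-keto ester under soft enolisation, the usual first stage in the preparation of 1,3-bis(silyloxy)dienes; the double-bond geometry of 20 is of no consequence.

Step 14
Reactants: 20 methyl 3-[(trimethylsilyl)oxy]pent-2-enoate
Product: 22 (3Z)-1-methoxy-1,3-bis[(trimethylsilyl)oxy]penta-1,3-diene, via lithium dienolate 21 (not isolated)
Conditions: LiN(i-Pr)2, THF, −78 °C; then Me3SiCl, −78 °C → rt
Reagents that add atoms: chlorotrimethylsilane C[Si](C)(C)Cl
Why: γ-Deprotonation of the vinylogous ester gives the dienolate 21, which is silylated on oxygen; the (3Z) diene, with the terminal methyl on the outside of the s-cis conformer, is the usual outcome and is the geometry the cycloaddition needs.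

Step 15
Reactants: 18 benzyl 6-(benzyloxy)-2-[(2S)-4-(but-2-ynoyloxy)-3-oxobutan-2-yl]-4-methoxy-3-methylbenzoate; 22 (3Z)-1-methoxy-1,3-bis[(trimethylsilyl)oxy]penta-1,3-diene
Product: 25 benzyl 6-(benzyloxy)-2-{(2S)-4-[(2,4-dihydroxy-5,6-dimethylbenzoyl)oxy]-3-oxobutan-2-yl}-4-methoxy-3-methylbenzoate, via cycloadduct 23 (not isolated), via bis(trimethylsilyl) ether 24 (not isolated)
Conditions: 22 (4 equiv), toluene, 120 °C, sealed tube; then 1 M HCl, THF, 0 °C
Reagents that add atoms: none
Why: The electron-rich diene 22 and the ynoate of 18 combine in a thermal, normal-demand [4+2] cycloaddition that is probably asynchronous: the methyl-bearing terminus of 22 bonds to the β-carbon of the ynoate (C5'–C6') and the ketene-acetal carbon to the α-carbon (C1'–C2'), giving the cyclohexa-1,4-diene 23. 1,4-Elimination of methanol from 23 aromatises it to the bis-silyl ether 24, and dilute acid then frees both phenols to give 25. The closest known reaction type is the Diels–Alder benzannulation of 1-methoxy-1,3-bis(silyloxy)-1,3-dienes with alkynoates, including β-alkyl alkynoates already held in an ester, to give 2,4-dihydroxybenzoates. Ring B is closed as a six-membered carbocycle by an intermolecular [4+2] cycloaddition in which both new ring bonds form between the two components. No stereocentre is created, since the two sp3 ring carbons of 23 become aromatic. The step needs regioselectivity, which the matched polarisation of the partners secures (largest HOMO coefficient at the methyl-bearing diene terminus, largest LUMO coefficient at the ynoate β-carbon), and chemoselectivity for the ynoate over the ketone, which the absence of any Lewis acid and of free O–H groups in 18 secures. C4 should survive because the medium is neutral and its aryl group, held perpendicular by two ortho substituents, cannot stabilise an enol.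

Step 16
Reactants: 25 benzyl 6-(benzyloxy)-2-{(2S)-4-[(2,4-dihydroxy-5,6-dimethylbenzoyl)oxy]-3-oxobutan-2-yl}-4-methoxy-3-methylbenzoate
Product: 27 [(3R,4S)-3,8-dihydroxy-6-methoxy-4,5-dimethyl-1-oxo-3,4-dihydro-1H-2-benzopyran-3-yl]methyl 2,4-dihydroxy-5,6-dimethylbenzoate, via keto acid 26 (not isolated)
Conditions: H2 (1 atm), Pd/C, EtOAc, rt
Reagents that add atoms: none
Why: Hydrogenolysis of the benzyl ester and the benzyl aryl ether; the freed δ-keto acid 26 should close by 6-exo-trig addition of the carboxyl to the ketone, under thermodynamic control, with C4 directing C3 to the anomer that has the 3-OH trans to the 4-methyl. The neutral conditions should neither epimerise C4 nor dehydrate the lactol.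

## Compound list

1 | 1-bromo-3,5-dimethoxybenzene | COc1cc(Br)cc(OC)c1 | starting material
2 | N-[(2-bromo-4,6-dimethoxyphenyl)methylidene]-N-methylmethanaminium chloride | COc1cc(Br)c(C=[N+](C)C)c(OC)c1.[Cl-] | intermediate
3 | 2-bromo-4,6-dimethoxybenzaldehyde | COc1cc(Br)c(C=O)c(OC)c1 | intermediate
4 | 1-bromo-3,5-dimethoxy-2-methylbenzene | COc1cc(Br)c(C)c(OC)c1 | intermediate
5 | (3,5-dimethoxy-2-methylphenyl)lithium | [Li]c1cc(OC)cc(OC)c1C | intermediate
6 | ethyl 2-(3,5-dimethoxy-2-methylphenyl)-2-oxoacetate | CCOC(=O)C(=O)c1cc(OC)cc(OC)c1C | intermediate
7 | ethyl 2-(3,5-dimethoxy-2-methylphenyl)prop-2-enoate | CCOC(=O)C(=C)c1cc(OC)cc(OC)c1C | intermediate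
8 | N-{[6-(3-ethoxy-3-oxoprop-1-en-2-yl)-2,4-dimethoxy-5-methylphenyl]methylidene}-N-methylmethanaminium chloride | CCOC(=O)C(=C)c1c(C=[N+](C)C)c(OC)cc(OC)c1C.[Cl-] | intermediate
9 | ethyl 2-(2-formyl-3,5-dimethoxy-6-methylphenyl)prop-2-enoate | CCOC(=O)C(=C)c1c(C=O)c(OC)cc(OC)c1C | intermediate
10 | ethyl 2-(2-formyl-3-hydroxy-5-methoxy-6-methylphenyl)prop-2-enoate | CCOC(=O)C(=C)c1c(C=O)c(O)cc(OC)c1C | intermediate
11 | 2-(3-ethoxy-3-oxoprop-1-en-2-yl)-6-hydroxy-4-methoxy-3-methylbenzoic acid | CCOC(=O)C(=C)c1c(C(=O)O)c(O)cc(OC)c1C | intermediate
12 | benzyl 6-(benzyloxy)-2-(3-ethoxy-3-oxoprop-1-en-2-yl)-4-methoxy-3-methylbenzoate | CCOC(=O)C(=C)c1c(C(=O)OCc2ccccc2)c(OCc2ccccc2)cc(OC)c1C | intermediate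
13 | 2-{3-(benzyloxy)-2-[(benzyloxy)carbonyl]-5-methoxy-6-methylphenyl}prop-2-enoic acid | C=C(C(=O)O)c1c(C(=O)OCc2ccccc2)c(OCc2ccccc2)cc(OC)c1C | intermediate
14 | (2S)-2-{3-(benzyloxy)-2-[(benzyloxy)carbonyl]-5-methoxy-6-methylphenyl}propanoic acid | COc1cc(OCc2ccccc2)c(C(=O)OCc2ccccc2)c(c1C)[C@H](C)C(=O)O | intermediate
15 | benzyl 6-(benzyloxy)-2-[(2S)-1-chloro-1-oxopropan-2-yl]-4-methoxy-3-methylbenzoate | COc1cc(OCc2ccccc2)c(C(=O)OCc2ccccc2)c(c1C)[C@H](C)C(Cl)=O | intermediate
16 | benzyl 6-(benzyloxy)-2-[(2S)-4-diazo-3-oxobutan-2-yl]-4-methoxy-3-methylbenzoate | COc1cc(OCc2ccccc2)c(C(=O)OCc2ccccc2)c(c1C)[C@H](C)C(=O)C=[N+]=[N-] | intermediate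
17 | but-2-ynoic acid | CC#CC(=O)O | starting material
18 | benzyl 6-(benzyloxy)-2-[(2S)-4-(but-2-ynoyloxy)-3-oxobutan-2-yl]-4-methoxy-3-methylbenzoate | COc1cc(OCc2ccccc2)c(C(=O)OCc2ccccc2)c(c1C)[C@H](C)C(=O)COC(=O)C#CC | intermediate
19 | methyl 3-oxopentanoate | CCC(=O)CC(=O)OC | starting material
20 | methyl 3-[(trimethylsilyl)oxy]pent-2-enoate (E/Z mixture, geometry not specified) | CCC(O[Si](C)(C)C)=CC(=O)OC | intermediate
21 | lithium (3Z)-1-methoxy-3-[(trimethylsilyl)oxy]penta-1,3-dien-1-olate | C/C=C(\O[Si](C)(C)C)C=C(OC)[O-].[Li+] | intermediate
22 | (3Z)-1-methoxy-1,3-bis[(trimethylsilyl)oxy]penta-1,3-diene | C/C=C(\O[Si](C)(C)C)C=C(OC)O[Si](C)(C)C | intermediate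
23 | benzyl 6-(benzyloxy)-2-{(2S)-4-[({6-methoxy-2,3-dimethyl-4,6-bis[(trimethylsilyl)oxy]cyclohexa-1,4-dien-1-yl}carbonyl)oxy]-3-oxobutan-2-yl}-4-methoxy-3-methylbenzoate (isomer mixture at the two transient sp3 ring carbons) | COc1cc(OCc2ccccc2)c(C(=O)OCc2ccccc2)c(c1C)[C@H](C)C(=O)COC(=O)C1=C(C)C(C)C(O[Si](C)(C)C)=CC1(OC)O[Si](C)(C)C | intermediate
24 | benzyl 6-(benzyloxy)-2-{(2S)-4-[(5,6-dimethyl-2,4-bis[(trimethylsilyl)oxy]benzoyl)oxy]-3-oxobutan-2-yl}-4-methoxy-3-methylbenzoate | COc1cc(OCc2ccccc2)c(C(=O)OCc2ccccc2)c(c1C)[C@H](C)C(=O)COC(=O)c1c(O[Si](C)(C)C)cc(O[Si](C)(C)C)c(C)c1C | intermediate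
25 | benzyl 6-(benzyloxy)-2-{(2S)-4-[(2,4-dihydroxy-5,6-dimethylbenzoyl)oxy]-3-oxobutan-2-yl}-4-methoxy-3-methylbenzoate | COc1cc(OCc2ccccc2)c(C(=O)OCc2ccccc2)c(c1C)[C@H](C)C(=O)COC(=O)c1c(O)cc(O)c(C)c1C | intermediate
26 | 2-{(2S)-4-[(2,4-dihydroxy-5,6-dimethylbenzoyl)oxy]-3-oxobutan-2-yl}-6-hydroxy-4-methoxy-3-methylbenzoic acid | COc1cc(O)c(C(=O)O)c(c1C)[C@H](C)C(=O)COC(=O)c1c(O)cc(O)c(C)c1C | intermediate
27 | [(3R,4S)-3,8-dihydroxy-6-methoxy-4,5-dimethyl-1-oxo-3,4-dihydro-1H-2-benzopyran-3-yl]methyl 2,4-dihydroxy-5,6-dimethylbenzoate | COc1cc(O)c2c(c1C)[C@H](C)[C@](O)(COC(=O)c1c(O)cc(O)c(C)c1C)OC2=O | target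

## Step count and least certain steps

Total: 16 steps. Longest linear sequence: 14 steps (steps 1–12, 15 and 16); the diene branch (steps 13 and 14) joins at step 15.

**Step 15 (key step).** The cycloaddition must join two methyl-bearing carbons, and a but-2-ynoate is a sluggish dienophile. At the temperature needed, the diene may decompose by silyl migration, add to the ketone in an aldol sense, or transfer silicon to the ketone enol with loss of configuration at C4, before ring B closes; addition in the reverse orientation is a lesser risk. The fallback makes ring B apart and forms the ester from the carboxylate side, so the hindered acid is never activated. It sets out from 16, 17 and 22 and returns at 25.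
- But-2-ynoic acid 17 would be benzylated (BnBr, K2CO3, DMF) to benzyl but-2-ynoate F1.
- F1 would be heated with 22 without solvent at 140 °C, conditions this simple ester tolerates, to give the cycloadduct F2, which loses methanol to the bis-silyl ether F3; dilute HCl would give benzyl 2,4-dihydroxy-5,6-dimethylbenzoate F4.
- Hydrogenolysis (H2, Pd/C) would give 2,4-dihydroxy-5,6-dimethylbenzoic acid F5.
- Diazoketone 16 would be treated with HBr in Et2O at 0 °C to give the bromomethyl ketone F6.
- F5 with KHCO3 in DMF, which ionises only the carboxyl, would displace bromide from F6 to give 25.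

**Step 10.** The aryl group on the alkene is forced perpendicular by its two ortho substituents, so slow turnover and poor facial discrimination are the likely failures. The fallback hydrogenates before the second ortho substituent exists. It sets out from 7 and returns at 14.
- Saponification of 7 (LiOH) would give 2-(3,5-dimethoxy-2-methylphenyl)prop-2-enoic acid F7.
- Hydrogenation with Ru(OAc)2[(S)-BINAP] under the conditions of step 10, now on an ordinary profen-type substrate, would give (2S)-2-(3,5-dimethoxy-2-methylphenyl)propanoic acid F8.
- Me3SiCHN2 in MeOH/toluene would give the methyl ester F9.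
- Vilsmeier–Haack formylation through the iminium chloride F10 would give the aldehyde F11; BCl3 would give the phenol F12; Pinnick oxidation would give the hydroxy acid F13; BnBr and K2CO3 would give the dibenzyl compound F14.
- Me3SnOH in 1,2-dichloroethane at 80 °C would cleave the methyl ester without base strong enough to epimerise the centre, giving 14.
- The price is two more steps and a stereocentre carried through five more operations.

**Step 5.** Attack at the carbon between the methoxy groups, or incomplete conversion because the reacting carbon is flanked by the acrylate, are the likely failures. The fallback reverses the order of formylation and C–C bond formation. It sets out from 4 and returns at 9.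
- Vilsmeier–Haack formylation of 4, whose regiochemistry is modelled by step 1, would give through the iminium chloride F15 the aldehyde 2-bromo-4,6-dimethoxy-3-methylbenzaldehyde F16.
- Stille coupling of F16 with ethyl 2-(tributylstannyl)prop-2-enoate (Pd(PPh3)4, CuI, DMF, 60 °C) would give 9; the ortho formyl group activates the bromide toward oxidative addition.

**Step 12.** The carbenoid may be diverted to the electron-rich arene or to the alkyne, or may dimerise, if O–H insertion is not fast enough. The fallback avoids a metal carbenoid. It sets out from 16 and returns at 18.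
- Acid-catalysed hydrolysis of 16 (0.5 M H2SO4, THF/H2O, 40 °C) would give the hydroxymethyl ketone F17.
- Steglich esterification of F17 with 17 (DCC, cat. DMAP, CH2Cl2, −20 → 0 °C) would give 18.

## Further compounds

F1 | step 15 | benzyl but-2-ynoate | CC#CC(=O)OCc1ccccc1
F2 | step 15 | benzyl 6-methoxy-2,3-dimethyl-4,6-bis[(trimethylsilyl)oxy]cyclohexa-1,4-diene-1-carboxylate (isomer mixture) | CC1C(C)=C(C(=O)OCc2ccccc2)C(OC)(O[Si](C)(C)C)C=C1O[Si](C)(C)C
F3 | step 15 | benzyl 5,6-dimethyl-2,4-bis[(trimethylsilyl)oxy]benzoate | Cc1c(C)c(O[Si](C)(C)C)cc(O[Si](C)(C)C)c1C(=O)OCc1ccccc1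
F4 | step 15 | benzyl 2,4-dihydroxy-5,6-dimethylbenzoate | Cc1c(C)c(O)cc(O)c1C(=O)OCc1ccccc1
F5 | step 15 | 2,4-dihydroxy-5,6-dimethylbenzoic acid | Cc1c(C)c(O)cc(O)c1C(=O)O
F6 | step 15 | benzyl 6-(benzyloxy)-2-[(2S)-4-bromo-3-oxobutan-2-yl]-4-methoxy-3-methylbenzoate | COc1cc(OCc2ccccc2)c(C(=O)OCc2ccccc2)c(c1C)[C@H](C)C(=O)CBr
F7 | step 10 | 2-(3,5-dimethoxy-2-methylphenyl)prop-2-enoic acid | C=C(C(=O)O)c1cc(OC)cc(OC)c1C
F8 | step 10 | (2S)-2-(3,5-dimethoxy-2-methylphenyl)propanoic acid | C[C@H](C(=O)O)c1cc(OC)cc(OC)c1C
F9 | step 10 | methyl (2S)-2-(3,5-dimethoxy-2-methylphenyl)propanoate | C[C@H](C(=O)OC)c1cc(OC)cc(OC)c1C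
F10 | step 10 | N-({2,4-dimethoxy-6-[(2S)-1-methoxy-1-oxopropan-2-yl]-5-methylphenyl}methylidene)-N-methylmethanaminium chloride | C[C@H](C(=O)OC)c1c(C=[N+](C)C)c(OC)cc(OC)c1C.[Cl-]
F11 | step 10 | methyl (2S)-2-(2-formyl-3,5-dimethoxy-6-methylphenyl)propanoate | C[C@H](C(=O)OC)c1c(C=O)c(OC)cc(OC)c1C
F12 | step 10 | methyl (2S)-2-(2-formyl-3-hydroxy-5-methoxy-6-methylphenyl)propanoate | C[C@H](C(=O)OC)c1c(C=O)c(O)cc(OC)c1C
F13 | step 10 | 6-hydroxy-4-methoxy-2-[(2S)-1-methoxy-1-oxopropan-2-yl]-3-methylbenzoic acid | C[C@H](C(=O)OC)c1c(C(=O)O)c(O)cc(OC)c1C
F14 | step 10 | benzyl 6-(benzyloxy)-4-methoxy-2-[(2S)-1-methoxy-1-oxopropan-2-yl]-3-methylbenzoate | C[C@H](C(=O)OC)c1c(C(=O)OCc2ccccc2)c(OCc2ccccc2)cc(OC)c1C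
F15 | step 5 | N-[(2-bromo-4,6-dimethoxy-3-methylphenyl)methylidene]-N-methylmethanaminium chloride | C[N+](C)=Cc1c(Br)c(C)c(OC)cc1OC.[Cl-]
F16 | step 5 | 2-bromo-4,6-dimethoxy-3-methylbenzaldehyde | O=Cc1c(Br)c(C)c(OC)cc1OC
F17 | step 12 | benzyl 6-(benzyloxy)-2-[(2S)-4-hydroxy-3-oxobutan-2-yl]-4-methoxy-3-methylbenzoate | COc1cc(OCc2ccccc2)c(C(=O)OCc2ccccc2)c(c1C)[C@H](C)C(=O)CO
A1 | alternative 1 | benzyl 6-[1-(2,2-dimethyl-1,3-dioxolan-4-yl)ethyl]-2,4-dihydroxy-5-methylbenzoate (configured as in the SMILES) | Cc1c(O)cc(O)c(C(=O)OCc2ccccc2)c1[C@H](C)[C@H]1COC(C)(C)O1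
A2 | alternative 1 | 6-[5-(2,2-dimethyl-1,3-dioxolan-4-yl)-3-methyl-2,4-dioxohexyl]-2,2-dimethyl-4H-1,3-dioxin-4-one (configured as in the SMILES) | CC1(C)OC(=CC(=O)O1)CC(=O)C(C)C(=O)[C@H](C)[C@H]1COC(C)(C)O1
A3 | alternative 2 | [8-(benzyloxy)-3-hydroxy-6-methoxy-4,5-dimethyl-1-oxo-3,4-dihydro-1H-2-benzopyran-3-yl]methyl 2,4-bis(benzyloxy)-5,6-dimethylbenzoate (configured as in the target) | COc1cc(OCc3ccccc3)c2c(c1C)[C@H](C)[C@](O)(COC(=O)c1c(OCc3ccccc3)cc(OCc3ccccc3)c(C)c1C)OC2=O
A4 | alternative 2 | [7-(benzyloxy)-2-hydroxy-5-methoxy-3,4-dimethyl-1-oxo-2,3-dihydro-1H-inden-2-yl]methyl 2,4-bis(benzyloxy)-5,6-dimethylbenzoate (configured as in the SMILES) | COc1cc(OCc3ccccc3)c2c(c1C)[C@H](C)[C@](O)(COC(=O)c1c(OCc3ccccc3)cc(OCc3ccccc3)c(C)c1C)C2=O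
A5 | alternative 3 | benzyl 2-{4-[2,4-bis(benzyloxy)-5,6-dimethylbenzoyl]oxy-3-[(triethylsilyl)oxy]butan-2-yl}-6-hydroxy-4-methoxy-3-methylbenzoate (configured as in the SMILES) | COc1cc(O)c(C(=O)OCc2ccccc2)c(c1C)[C@H](C)[C@@H](O[Si](CC)(CC)CC)COC(=O)c1c(OCc2ccccc2)cc(OCc2ccccc2)c(C)c1C
A6 | alternative 3 | benzyl 6-{[2,4-bis(benzyloxy)-5,6-dimethylbenzoyl]oxy}-4-methyl-5-[(triethylsilyl)oxy]hex-2-ynoate (configured as in the SMILES) | O=C(OCc1ccccc1)C#C[C@H](C)[C@@H](O[Si](CC)(CC)CC)COC(=O)c1c(OCc2ccccc2)cc(OCc2ccccc2)c(C)c1C
A7 | alternative 3 | (3Z)-1,3-dimethoxy-1-[(trimethylsilyl)oxy]penta-1,3-diene | C/C=C(\OC)C=C(OC)O[Si](C)(C)C
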